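**Plan**

- Feature: the chain C1(=O)–C2H–C3H–C4(=O) carries its two ketone carbons on neighbouring stereocentres C2 and C3, each bearing a 4-hydroxybenzyl group, in the meso (2R,3S) arrangement. This is the imprint of a syn addition of two one-carbon carbonyl units across a Z C2=C3 double bond. The only rings are four benzene rings, all bought ready-made.
- Retrosynthesis: first the two aryl–C(=O) bonds (C1–aryl, C4–aryl), leading back to a bis(Weinreb amide) and two equivalents of a resorcinol-derived aryllithium. Then C1–C2 and C3–C4 together, back to a Z-1,4-diarylbut-2-ene, two CO and two methanol. Last C2=C3, a Wittig disconnection into two halves that both come from tyrosol.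
- Forward: benzylated tyrosol is divided into a phosphonium salt and an arylacetaldehyde; the Wittig reaction joins C2=C3; the palladium-catalysed double methoxycarbonylation adds C1 and C4; the two resorcinol rings are attached as an aryllithium; hydrogenolysis frees the six phenols. No ring is closed at any stage.
- Stereochemistry: the Z geometry comes from the lithium-free Wittig reaction and is converted into the meso relation by the syn-specific dicarbonylation. All later steps avoid conditions that epimerise C2 or C3.

Key step: step 6

Remark on the chemistry: the descriptors in the target SMILES correspond to (2S,3R), i.e. the achiral meso diastereomer, so only the relative configuration has to be controlled.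

**Route**

Step 1
Reactants: 1 tyrosol; 2 benzyl bromide
Product: 3 2-[4-(benzyloxy)phenyl]ethanol
Conditions: K2CO3, acetone, reflux
Reagents that add atoms: none
Why: Williamson ether synthesis, in which K2CO3 deprotonates only the phenol (far more acidic than the primary alcohol), so benzylation should be confined to the phenolic oxygen.

Step 2
Reactants: 3 2-[4-(benzyloxy)phenyl]ethanol (first portion)
Product: 4 1-(benzyloxy)-4-(2-bromoethyl)benzene
Conditions: CBr4, PPh3, CH2Cl2, 0 °C → rt
Reagents that add atoms: tetrabromomethane, BrC(Br)(Br)Br
Why: Appel reaction, in which the primary alcohol is activated as an alkoxyphosphonium ion and displaced by bromide under neutral conditions that leave the benzyl ether alone.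

Step 3
Reactants: 4 1-(benzyloxy)-4-(2-bromoethyl)benzene
Product: 5 {2-[4-(benzyloxy)phenyl]ethyl}triphenylphosphonium bromide
Conditions: PPh3, MeCN, reflux
Reagents that add atoms: triphenylphosphine, c1ccc(cc1)P(c1ccccc1)c1ccccc1
Why: SN2 quaternisation of triphenylphosphine by the unhindered primary bromide, the standard preparation of a Wittig salt.

Step 4
Reactants: 3 2-[4-(benzyloxy)phenyl]ethanol (second portion)
Product: 6 [4-(benzyloxy)phenyl]acetaldehyde
Conditions: Dess–Martin periodinane, CH2Cl2, 0 °C → rt; Na2S2O3/NaHCO3 work-up; used at once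
Reagents that add atoms: none
Why: Dess–Martin oxidation, which stops at the aldehyde under near-neutral, base-free conditions, important because the arylacetaldehyde enolises and self-condenses easily and is therefore not stored.

Step 5
Reactants: 5 {2-[4-(benzyloxy)phenyl]ethyl}triphenylphosphonium bromide; 6 [4-(benzyloxy)phenyl]acetaldehyde
Product: 8 (Z)-1,4-bis[4-(benzyloxy)phenyl]but-2-ene, via phosphorus ylide 7 (not isolated)
Conditions: NaN(SiMe3)2, THF, −78 → 0 °C; then 6, −78 °C → rt
Reagents that add atoms: none
Why: Wittig reaction of a non-stabilised ylide under lithium-free conditions, where kinetically controlled formation of the cis-oxaphosphetane and its syn cycloreversion should deliver the Z C2=C3 double bond, while cold addition of the aldehyde to the ylide limits enolisation of 6.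

Step 6
Reactants: 8 (Z)-1,4-bis[4-(benzyloxy)phenyl]but-2-ene; 9 carbon monoxide (2 equiv); 10 methanol (2 equiv, also co-solvent)
Product: 11 dimethyl meso-(2R,3S)-2,3-bis[4-(benzyloxy)benzyl]succinate
Conditions: Pd(O2CCF3)2 (2 mol%), N,N′-bis(2,6-dimethylphenyl)butane-2,3-diimine (2.2 mol%), p-TsOH·H2O (4 mol%), p-benzoquinone (1.5 equiv), CO (4 bar), MeOH/THF 7:1, 20 °C
Reagents that add atoms: none
Why: Pd(O2CCF3)2 and the diimine give a cationic divalent palladium centre that takes up CO and methanol to form a Pd–CO2Me unit; the alkene inserts into this bond by syn migratory insertion (C1–C2), CO inserts into the new Pd–alkyl bond with retention at carbon (C3–C4), and methanolysis of the acyl releases the second ester and zerovalent palladium, which p-benzoquinone and the acid return to the divalent state. The closest known reaction is the syn-specific oxidative bis(alkoxycarbonylation) of cis-1,2-disubstituted alkenes with divalent palladium, CO, an alcohol and an oxidant. No ring is closed. Both new stereocentres, C2 and C3, are controlled by the Z geometry of 8 combined with the syn course of the two C–C bond formations, so that only the meso (2R,3S) diester can arise whichever alkene face is attacked. The step needs CO insertion to outrun β-hydride elimination toward the benzylic CH2, which would give a styrene and a palladium hydride able to isomerise 8; the CO pressure, the low temperature and the chelating diimine with ortho-disubstituted N-aryl groups, which leaves a single cis site that CO occupies, are chosen to secure this, and the symmetrically substituted alkene raises no regiochemical question.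

Step 7
Reactants: 11 dimethyl meso-(2R,3S)-2,3-bis[4-(benzyloxy)benzyl]succinate
Product: 12 meso-(2R,3S)-2,3-bis[4-(benzyloxy)benzyl]-N1,N4-dimethoxy-N1,N4-dimethylsuccinamide
Conditions: MeNHOMe·HCl (5 equiv), Me3Al (5 equiv), CH2Cl2, 0 → 40 °C; cold 1 M HCl work-up
Reagents that add atoms: N,O-dimethylhydroxylamine hydrochloride, CNOC.Cl
Why: Weinreb amidation of both ester groups by the dimethylaluminium amide made in the flask from Me3Al and MeNHOMe·HCl, a Lewis acidic and non-basic aminolysis of esters that should not touch the α-stereocentres, so the meso relation is kept.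

Step 8
Reactants: 13 4-bromoresorcinol; 2 benzyl bromide (2 equiv)
Product: 14 2,4-bis(benzyloxy)-1-bromobenzene
Conditions: K2CO3, DMF, 60 °C
Reagents that add atoms: none
Why: Twofold Williamson ether synthesis, which masks both phenols against the organolithium chemistry to come and leaves the aryl bromide untouched.

Step 9
Reactants: 12 meso-(2R,3S)-2,3-bis[4-(benzyloxy)benzyl]-N1,N4-dimethoxy-N1,N4-dimethylsuccinamide; 14 2,4-bis(benzyloxy)-1-bromobenzene (2 equiv)
Product: 16 meso-(2R,3S)-1,4-bis[2,4-bis(benzyloxy)phenyl]-2,3-bis[4-(benzyloxy)benzyl]butane-1,4-dione, via aryllithium 15 (not isolated)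
Conditions: 14 and n-BuLi (each in slight excess over 2 equiv per 12), THF, −78 °C; then 12, −78 → −20 °C; aq. NH4Cl
Reagents that add atoms: none
Why: Bromine–lithium exchange followed by a twofold Weinreb ketone synthesis, in which each of the two amide groups takes up one aryllithium (two molecules of 14 per molecule of 12) to give a chelated tetrahedral adduct that cannot add a second time and collapses to the aryl ketone only on work-up, while the low temperature keeps the aryllithium from deprotonating C2 or C3, so the meso configuration is carried over.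

Step 10
Reactants: 16 meso-(2R,3S)-1,4-bis[2,4-bis(benzyloxy)phenyl]-2,3-bis[4-(benzyloxy)benzyl]butane-1,4-dione
Product: 17 meso-(2R,3S)-1,4-bis(2,4-dihydroxyphenyl)-2,3-bis(4-hydroxybenzyl)butane-1,4-dione
Conditions: H2 (1 atm), 10% Pd/C, EtOAc/MeOH, rt
Reagents that add atoms: none
Why: Catalytic hydrogenolysis of the six benzyl aryl ethers under neutral conditions, which is expected to be much faster than reduction of the electron-rich aryl ketones and cannot epimerise C2 or C3, so the meso target should result.

**Compound list**

1 | tyrosol, 4-(2-hydroxyethyl)phenol | OCCc1ccc(O)cc1 | starting material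
2 | benzyl bromide | BrCc1ccccc1 | starting material
3 | 2-[4-(benzyloxy)phenyl]ethanol | OCCc1ccc(OCc2ccccc2)cc1 | intermediate
4 | 1-(benzyloxy)-4-(2-bromoethyl)benzene | BrCCc1ccc(OCc2ccccc2)cc1 | intermediate
5 | {2-[4-(benzyloxy)phenyl]ethyl}triphenylphosphonium bromide | [Br-].c1ccccc1[P+](CCc1ccc(OCc2ccccc2)cc1)(c1ccccc1)c1ccccc1 | intermediate
6 | [4-(benzyloxy)phenyl]acetaldehyde | O=CCc1ccc(OCc2ccccc2)cc1 | intermediate
7 | {2-[4-(benzyloxy)phenyl]ethylidene}triphenylphosphorane (ylide, formed in the flask) | c1ccccc1P(=CCc1ccc(OCc2ccccc2)cc1)(c1ccccc1)c1ccccc1 | intermediate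
8 | (Z)-1,4-bis[4-(benzyloxy)phenyl]but-2-ene | C(/C=C\Cc1ccc(OCc2ccccc2)cc1)c1ccc(OCc2ccccc2)cc1 | intermediate
9 | carbon monoxide | [C-]#[O+] | starting material
10 | methanol | CO | starting material
11 | dimethyl meso-(2R,3S)-2,3-bis[4-(benzyloxy)benzyl]succinate | COC(=O)[C@@H](Cc1ccc(OCc2ccccc2)cc1)[C@@H](Cc1ccc(OCc2ccccc2)cc1)C(=O)OC | intermediate
12 | meso-(2R,3S)-2,3-bis[4-(benzyloxy)benzyl]-N1,N4-dimethoxy-N1,N4-dimethylsuccinamide | CON(C)C(=O)[C@@H](Cc1ccc(OCc2ccccc2)cc1)[C@@H](Cc1ccc(OCc2ccccc2)cc1)C(=O)N(C)OC | intermediate
13 | 4-bromoresorcinol, 4-bromobenzene-1,3-diol | Oc1ccc(Br)c(O)c1 | starting material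
14 | 2,4-bis(benzyloxy)-1-bromobenzene | Brc1ccc(OCc2ccccc2)cc1OCc1ccccc1 | intermediate
15 | [2,4-bis(benzyloxy)phenyl]lithium (formed in the flask) | [Li]c1ccc(OCc2ccccc2)cc1OCc1ccccc1 | intermediate
16 | meso-(2R,3S)-1,4-bis[2,4-bis(benzyloxy)phenyl]-2,3-bis[4-(benzyloxy)benzyl]butane-1,4-dione | O=C(c1ccc(OCc2ccccc2)cc1OCc1ccccc1)[C@@H](Cc1ccc(OCc2ccccc2)cc1)[C@@H](Cc1ccc(OCc2ccccc2)cc1)C(=O)c1ccc(OCc2ccccc2)cc1OCc1ccccc1 | intermediate
17 | meso-(2R,3S)-1,4-bis(2,4-dihydroxyphenyl)-2,3-bis(4-hydroxybenzyl)butane-1,4-dione (CNP0406969.1) | O=C(c1ccc(O)cc1O)[C@@H](Cc1ccc(O)cc1)[C@@H](Cc1ccc(O)cc1)C(=O)c1ccc(O)cc1O | target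

**Step count**

Total: 10 steps. Longest linear sequence: 8 steps from tyrosol (steps 1, 2, 3, 5, 6, 7, 9, 10).

**Steps most likely to fail**

Step 6. After the syn carbopalladation, β-hydride elimination toward the benzylic CH2 may outrun CO insertion, and the palladium hydride so formed may move the skipped double bond into conjugation with an arene, so that the diester is not formed. The fallback gives up stereospecific control and relies on separation. It sets out from benzyl bromide 2, which O-benzylates commercial methyl 3-(4-hydroxyphenyl)propanoate (K2CO3, acetone) to methyl 3-[4-(benzyloxy)phenyl]propanoate F1. Its lithium enolate (LiN(iPr)2, THF, −78 °C) is coupled oxidatively with CuBr2, two molecules of F1 giving one 2,3-disubstituted succinate. This should form as a mixture of 11 and racemic dimethyl (2R*,3R*)-2,3-bis[4-(benzyloxy)benzyl]succinate F2. The meso form is separated by crystallisation or chromatography, F2 can be re-equilibrated with NaOMe in MeOH and recycled, and the route is rejoined at 11.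

Step 9. The bulky ortho-alkoxy aryllithium may act as a base toward the hindered, α-branched amide, so that enolisation (loss of the meso relation) or arrest after a single addition competes with the double ketone formation. The fallback sets out from diester 11, which Me2AlSEt (from Me3Al and EtSH, CH2Cl2) converts into S,S′-diethyl meso-(2R,3S)-2,3-bis[4-(benzyloxy)benzyl]butanebis(thioate) F3. Aryllithium 15 is trapped with B(OiPr)3 and hydrolysed to [2,4-bis(benzyloxy)phenyl]boronic acid F4. A Liebeskind–Srogl coupling of F3 with two equivalents of F4 (Pd2(dba)3, i.e. tris(dibenzylideneacetone)dipalladium, tri(2-furyl)phosphine, copper thiophene-2-carboxylate Cu(O2C-C4H3S), THF, 50 °C) forms both aryl ketones without base and comes back to the route at 16.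

Step 5. The basic ylide may enolise the arylacetaldehyde instead of adding to it, and any leakage to the E isomer or base-induced migration of the double bond would be passed on by step 6 as the racemic diester. The fallback sets out from benzyl bromide 2, which O-benzylates commercial 4-allylphenol (K2CO3, acetone) to 1-(benzyloxy)-4-(prop-2-en-1-yl)benzene F5. Z-selective homometathesis of F5 (THF, 35 °C, ethene swept out) then gives the alkene and rejoins the route at 8. The catalyst is the cyclometalated ruthenium nitrate carbene complex Ru(ONO2)(=CH-C6H4-2-OiPr)(C22H29N2), overall C32H41N3O4Ru. Its C22H29N2 ligand is 1-(adamantane-1,2-diyl)-3-mesitylimidazolidin-2-ylidene, bound through the carbene carbon and one adamantyl carbon.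

**Further compounds**

F1 | step 6 | methyl 3-[4-(benzyloxy)phenyl]propanoate | COC(=O)CCc1ccc(OCc2ccccc2)cc1
F2 | step 6 | racemic dimethyl (2R*,3R*)-2,3-bis[4-(benzyloxy)benzyl]succinate (2S,3S enantiomer drawn) | COC(=O)[C@@H](Cc1ccc(OCc2ccccc2)cc1)[C@H](Cc1ccc(OCc2ccccc2)cc1)C(=O)OC
F3 | step 9 | S,S′-diethyl meso-(2R,3S)-2,3-bis[4-(benzyloxy)benzyl]butanebis(thioate) | CCSC(=O)[C@@H](Cc1ccc(OCc2ccccc2)cc1)[C@@H](Cc1ccc(OCc2ccccc2)cc1)C(=O)SCC
F4 | step 9 | [2,4-bis(benzyloxy)phenyl]boronic acid | OB(O)c1ccc(OCc2ccccc2)cc1OCc1ccccc1
F5 | step 5 | 1-(benzyloxy)-4-(prop-2-en-1-yl)benzene | C=CCc1ccc(OCc2ccccc2)cc1
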